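The numbers are assumed; the result is computed.

In a one-step world starting material and reagent would simply make target, and the order of addition would change the clock and nothing more; these flasks also lose target by two further steps.

all flasks: time 50 min
- west: starting material 37 mM (fed, over 40 min); reagent 1.00 equiv; all else is in the flask from the start; the feed brings no volume worth counting
- north-west: starting material 37 mM; reagent 1.00 equiv (fed, over 40 min); all else is in the flask from the start; the feed brings no volume worth counting
- south-west: starting material 37 mM; reagent 1.00 equiv (in portions, 2, over 40 min); first portion at the start, last at 40 min
- north: starting material 37 mM; reagent 1.00 equiv; everything together at the start

    starting material + reagent → target + released group (k1 = 0.069 M⁻¹ s⁻¹)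
    starting material + target → side product A (k2 = 0.050 M⁻¹ s⁻¹)
    target + released group → side product B (k3 = 0.025 M⁻¹ s⁻¹)

- a species is counted by the starting material in it: one side product A counts as two
- run time (west): 50 min

1. the best flask by amount of target, in percent of the starting material charged; "all alike" if 1.5 percentage points covers them all (west / north-west / south-west / north / all alike)
2. amount of target at the end, in percent of the starting material charged, west
3. amount of target at the end, in percent of the starting material charged, north-west
4. amount of target at the end, in percent of the starting material charged, south-west
5. amount of target at the end, in percent of the starting material charged, north

The bench rule I reached for was to feed the starting material slowly, so that [starting material] stays low and the second step starves. By that rule the feed in west qualified, since its dosing time is 6.1 lifetimes of starting material against everything charged, more than one. But the rule stopped working when I held the second step against the first, because both carry [starting material] and it cancels from their ratio: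

rate of second step / rate of first step = 0.050 M⁻¹ s⁻¹ [target] / (0.069 M⁻¹ s⁻¹ [reagent])

So I froze the ratio of the two rate constants, the selectivity factor in the usual term:

[target] / [reagent] = 0.069 M⁻¹ s⁻¹ / 0.050 M⁻¹ s⁻¹ = 1.38

This is the break-even ratio, the [target]/[reagent] above which starting material, third step aside, destroys more target than it makes. With reagent charged at 1.00 equiv, percentages of the two charges compare directly.

For north, with the third step set aside, I followed target against reagent up to break-even and reckoned a peak of 42.8% of the charge with 31.0% of the reagent left. From there I treated the first two steps as over, an estimate, and started the clock one lifetime of the first step late, after 6.53 min, which left 43.5 min. The third step takes target and released group one for one, so I froze their difference at 26 of the charge, and [target]/([target] + difference) then falls exponentially at 0.0145 min⁻¹: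

[target]/([target] + difference) at the end = 0.331

[target] at the end, north = 12.9% I expected west to lead, since its starting material arrives on average 30.0 min before the end, less than the 50 min in north.

The forecast chose west, giving 22% for west, 17% for north-west, 13% for south-west and 10% for north, and said of north-west, “Excess starting material meets the target throughout”.

West ended best at 26.0%, against 19.4% in north-west, 14.8% in south-west and 15.4% in north. Just before its last addition, at 40.0 min, south-west held 8.06% target beside 3.29% reagent, a ratio of 2.45, above break-even, while west ended at 0.847, below it. The neighbour of west charged with 0.600 equiv of reagent ended at a ratio of 1.67, above break-even, with target at 15.5%.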